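Rings: upper flavan unit = A (benzo), C (pyran), B (4-hydroxyphenyl); lower gallocatechin unit = D (benzo), F (pyran), E (pyrogallol). Retrosynthetic cuts, in order: the seven O-benzyl groups, upper O1–C2, upper C4–C4a, upper C3–C4, and the bond from upper C4 to C8 of ring D.
Enabling feature: upper C2 is a benzylic ether carbon para to the free 4'-OH of ring B. C2, ring B and O4' can therefore merge into a planar para-quinone methide that carries no memory of the carbinol configuration and is closed by the ring A oxygen O1.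
Forward order: rings D, E and F come intact from (+)-gallocatechin. C8 is formylated (future C4) and condensed with a ring B acetophenone (C3–C4). Ring A is then added to the enone (C4–C4a), the ketone is reduced, ring C is closed last, and all benzyl groups are removed.
Stereochemistry: lower C2 (R) and C3 (S) come from the chiral pool, upper C4 (R) from a chiral diene–rhodium catalyst, and upper C2 (S) from a chiral phosphoric acid.

Key step: step 13

Assumption: the antipodes of the diene ligand and of the phosphoric acid are those expected by analogy with simple (E)-enones and with intermolecular 1,6-additions. For a substrate this crowded the sense must be confirmed in the first run, and the mirror-image catalyst is taken if it proves reversed.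

Step 1
Reactants: 1 (+)-gallocatechin
Product: 2 5,7,3',4',5'-penta-O-benzyl-(+)-gallocatechin (2R,3S; 3-OH free)
Conditions: BnBr, K2CO3, degassed DMF, Ar, 0 °C → rt
Reagents that add atoms: benzyl bromide, BrCc1ccccc1
Why: Williamson etherification in which carbonate deprotonates only the five phenols, so the secondary 3-OH stays free, C2 and C3 keep the natural 2R,3S configuration, and exclusion of air protects the pyrogallol ring E.

Step 2
Reactants: 2 5,7,3',4',5'-penta-O-benzyl-(+)-gallocatechin
Product: 3 3,5,7,3',4',5'-hexa-O-benzyl-(+)-gallocatechin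
Conditions: NaH, BnBr, n-Bu4NI (cat.), THF/DMF, 0 °C → rt
Reagents that add atoms: benzyl bromide, BrCc1ccccc1
Why: Williamson etherification of the remaining secondary alkoxide; with every phenol capped, ring F can no longer open through a quinone methide, so the strong base leaves C2 untouched.

Step 3
Reactants: 3 3,5,7,3',4',5'-hexa-O-benzyl-(+)-gallocatechin
Product: 4 8-bromo-hexa-O-benzyl-(+)-gallocatechin
Conditions: NBS (1 equiv), CH2Cl2, dark, −78 → −20 °C
Reagents that add atoms: N-bromosuccinimide, O=C1CCC(=O)N1Br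
Why: Electrophilic aromatic bromination; in 5,7-di-O-benzyl flavan-3-ols C8 is the most nucleophilic ring carbon, and one equivalent of NBS at low temperature is known to stop at the 8-bromide.

Step 4
Reactants: 4 8-bromo-hexa-O-benzyl-(+)-gallocatechin
Product: 6 hexa-O-benzyl-(+)-gallocatechin-8-carbaldehyde, via 8-lithio species 5 (not isolated)
Conditions: n-BuLi, THF, −78 °C; DMF, −78 → 0 °C; aq NH4Cl
Reagents that add atoms: N,N-dimethylformamide, CN(C)C=O
Why: Bromine–lithium exchange outruns any attack on the benzyl ethers at −78 °C, and the aryllithium is formylated by DMF (Bouveault aldehyde synthesis), which installs the carbon that becomes upper C4.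

Step 5
Reactants: 7 4-hydroxyacetophenone
Product: 8 4'-(methoxymethoxy)acetophenone
Conditions: MOMCl, K2CO3, acetone, 0 °C → rt
Reagents that add atoms: chloromethyl methyl ether, COCCl
Why: Williamson-type O-alkylation of an acidic phenol gives a base-stable acetal that keeps the ketone enolisable and electrophilic through the next three steps.

Step 6
Reactants: 6 hexa-O-benzyl-(+)-gallocatechin-8-carbaldehyde; 8 4'-(methoxymethoxy)acetophenone
Product: 9 (E)-3-(hexa-O-benzylgallocatechin-8-yl)-1-[4-(methoxymethoxy)phenyl]prop-2-en-1-one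
Conditions: KOH, EtOH/THF, rt → 40 °C
Reagents that add atoms: none
Why: Claisen–Schmidt condensation; the aldehyde cannot enolise, loss of water from the aldol is driven by conjugation with electron-rich ring D and gives the E-enone, and benzyl and MOM ethers are inert to hydroxide.

Step 7
Reactants: 10 3-(benzyloxy)phenol
Product: 11 5-(benzyloxy)-2-bromophenol
Conditions: NBS, i-Pr2NH (10 mol%), CH2Cl2, −20 → 0 °C
Reagents that add atoms: N-bromosuccinimide, O=C1CCC(=O)N1Br
Why: Amine-catalysed ortho-bromination of a phenol with NBS in a non-polar solvent delivers bromine next to the hydrogen-bonded hydroxyl; of the two ortho positions only C6 is unhindered and also para to the benzyloxy group, and the weakly polar ortho-bromophenol should separate easily from any para isomer.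

Step 8
Reactants: 11 5-(benzyloxy)-2-bromophenol
Product: 12 4-(benzyloxy)-1-bromo-2-(methoxymethoxy)benzene
Conditions: MOMCl, K2CO3, acetone, rt
Reagents that add atoms: chloromethyl methyl ether, COCCl
Why: Williamson-type alkylation; the small MOM acetal masks the future O1 without adding bulk next to the carbon that must pass from boron to rhodium and on to a crowded β-carbon.

Step 9
Reactants: 12 4-(benzyloxy)-1-bromo-2-(methoxymethoxy)benzene
Product: 14 [4-(benzyloxy)-2-(methoxymethoxy)phenyl]boronic acid, via aryllithium 13 (not isolated)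
Conditions: n-BuLi, THF, −78 °C; B(Oi-Pr)3, −78 °C → rt; aq NH4Cl
Reagents that add atoms: triisopropyl borate, CC(C)OB(OC(C)C)OC(C)C; water, O
Why: Bromine–lithium exchange, trapping with a borate ester and mild hydrolysis is the standard route to arylboronic acids; the ortho MOM oxygen stabilises the aryllithium by chelation and survives the near-neutral work-up.

Step 10
Reactants: 9 (E)-3-(hexa-O-benzylgallocatechin-8-yl)-1-[4-(methoxymethoxy)phenyl]prop-2-en-1-one; 14 [4-(benzyloxy)-2-(methoxymethoxy)phenyl]boronic acid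
Product: 15 (3R)-3-[4-(benzyloxy)-2-(methoxymethoxy)phenyl]-3-(hexa-O-benzylgallocatechin-8-yl)-1-[4-(methoxymethoxy)phenyl]propan-1-one
Conditions: [RhCl(C2H4)2]2 (2.5 mol%), (1S,4S)-2,5-diphenylbicyclo[2.2.2]octa-2,5-diene (5.5 mol%), KOH (20 mol%), 1,4-dioxane/H2O 10:1, 50 °C, 14 added in portions
Reagents that add atoms: none
Why: Hayashi–Miyaura reaction, in which the aryl–rhodium species formed by transmetalation inserts the enone and water protonates the resulting rhodium enolate; the C2-symmetric diene shields one enone face so that ring A arrives on the Si face of the β-carbon and sets upper C4 as R under catalyst control, and a ketone acceptor is used because it leaves no room for competing 1,2-addition.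

Step 11
Reactants: 15 (3R)-3-[4-(benzyloxy)-2-(methoxymethoxy)phenyl]-3-(hexa-O-benzylgallocatechin-8-yl)-1-[4-(methoxymethoxy)phenyl]propan-1-one
Product: 16 (3R)-3-[4-(benzyloxy)-2-hydroxyphenyl]-3-(hexa-O-benzylgallocatechin-8-yl)-1-(4-hydroxyphenyl)propan-1-one
Conditions: 3 M aq HCl, THF/i-PrOH, 45 °C
Reagents that add atoms: none
Why: Acid hydrolysis of the two phenolic MOM acetals is done at the ketone stage, where no ionisable carbinol exists; benzyl ethers survive, the β-acyl group disfavours heterolysis at C4, and the water present keeps the freed ring A phenol and the ketone on the open hydroxy ketone side rather than the 4H-chromene.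

Step 12
Reactants: 16 (3R)-3-[4-(benzyloxy)-2-hydroxyphenyl]-3-(hexa-O-benzylgallocatechin-8-yl)-1-(4-hydroxyphenyl)propan-1-one
Product: 17 (1RS,3R)-3-[4-(benzyloxy)-2-hydroxyphenyl]-3-(hexa-O-benzylgallocatechin-8-yl)-1-(4-hydroxyphenyl)propan-1-ol (both C1 epimers)
Conditions: NaBH4 (excess), THF/MeOH, 0 °C → rt; pH 7 phosphate buffer; Et3N-washed silica
Reagents that add atoms: none
Why: Borohydride reduction of an aryl ketone; no control at the new carbinol carbon is needed because both epimers converge in the next step, and the neutral work-up should prevent early ionisation of the 4-hydroxybenzylic alcohol.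

Step 13
Reactants: 17 (1RS,3R)-3-[4-(benzyloxy)-2-hydroxyphenyl]-3-(hexa-O-benzylgallocatechin-8-yl)-1-(4-hydroxyphenyl)propan-1-ol
Product: 19 (2S,4R)-7-benzyloxy-2-(4-hydroxyphenyl)-4-(hexa-O-benzylgallocatechin-8-yl)chromane, via para-quinone methide 18 (not isolated)
Conditions: (R)-TRIP [(R)-3,3'-bis(2,4,6-triisopropylphenyl)-1,1'-binaphthyl-2,2'-diyl hydrogen phosphate] (10 mol%), 5 Å MS, toluene/CH2Cl2 (0.01 M), 0 °C → rt, followed by HPLC; Et3N quench
Reagents that add atoms: none
Why: Proposed new method: the acid protonates the carbinol oxygen of either epimer of 17 while its phosphoryl oxygen takes the 4'-OH proton, so both epimers lose water to the same planar para-quinone methide 18, and the ring A phenol then adds to the methide carbon in an oxa-1,6-addition that rearomatises ring B. The closest known reaction types are the chiral phosphoric acid catalysed 1,6-addition of external nucleophiles to para-quinone methides made in situ from 4-hydroxybenzyl alcohols and the achiral acid cyclisation of 1-aryl-3-(2-hydroxyaryl)propan-1-ols to flavans, whereas an internal phenol closing onto an alkyl-substituted methide under catalyst control has not been shown. Ring C closes 6-exo-trig, because the attacked C2=C1' bond lies outside the new ring. C2 should be set as S by the catalyst, whose phosphate bridges the quinone methide oxygen and the attacking hydroxyl and leaves the Si face of C2 open, while the fixed 4R centre adds only a modest bias, since the bulky ring D aryl can sit pseudoaxial, away from H-5, in the half-chair leading to the 2,4-trans product. Chemoselectivity rests on the substrate: the ring A hydroxyl is the only free nucleophile within reach, the rival six-ring closure through O7 of ring D is blocked by its benzyl group, and indane formation is excluded because both positions ortho to C8 of ring D are substituted and C5 of ring A is meta to both oxygens. Tautomerisation of 18 to the 4-hydroxystyrene is undone by reprotonation and does not touch C4, but 19 can itself reopen under acid toward the likely more stable 2,4-cis isomer, so sieves make the loss of water irreversible and the run is quenched as soon as 17 is consumed.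

Step 14
Reactants: 19 (2S,4R)-7-benzyloxy-2-(4-hydroxyphenyl)-4-(hexa-O-benzylgallocatechin-8-yl)chromane
Product: 20 target CNP0220331.3, (2S,4R)-7,4'-dihydroxyflavan-(4→8)-(2R,3S)-gallocatechin
Conditions: H2 (1 atm), Pd(OH)2/C, THF/MeOH, rt
Reagents that add atoms: none
Why: Catalytic hydrogenolysis removes the seven acyclic benzyl ethers under neutral conditions; the cyclic benzylic ethers O1–C2 of both units are known to withstand these conditions in flavans and flavan-3-ols, no acid is present to reopen ring C, and so all four stereocentres should reach the target unchanged.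

Compound list
1 | (+)-gallocatechin (2R,3S) | Oc1cc(O)c2c(c1)O[C@H](c1cc(O)c(O)c(O)c1)[C@@H](O)C2 | starting material
2 | 5,7,3',4',5'-penta-O-benzyl-(+)-gallocatechin | c1c(OCc5ccccc5)cc(OCc5ccccc5)c2c1O[C@H](c1cc(OCc5ccccc5)c(OCc5ccccc5)c(OCc5ccccc5)c1)[C@@H](O)C2 | intermediate
3 | 3,5,7,3',4',5'-hexa-O-benzyl-(+)-gallocatechin | c1c(OCc5ccccc5)cc(OCc5ccccc5)c2c1O[C@H](c1cc(OCc5ccccc5)c(OCc5ccccc5)c(OCc5ccccc5)c1)[C@@H](OCc5ccccc5)C2 | intermediate
4 | 8-bromo-hexa-O-benzyl-(+)-gallocatechin | Brc1c(OCc5ccccc5)cc(OCc5ccccc5)c2c1O[C@H](c1cc(OCc5ccccc5)c(OCc5ccccc5)c(OCc5ccccc5)c1)[C@@H](OCc5ccccc5)C2 | intermediate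
5 | 8-lithio-hexa-O-benzyl-(+)-gallocatechin (not isolated) | [Li]c1c(OCc5ccccc5)cc(OCc5ccccc5)c2c1O[C@H](c1cc(OCc5ccccc5)c(OCc5ccccc5)c(OCc5ccccc5)c1)[C@@H](OCc5ccccc5)C2 | intermediate
6 | hexa-O-benzyl-(+)-gallocatechin-8-carbaldehyde | O=Cc1c(OCc5ccccc5)cc(OCc5ccccc5)c2c1O[C@H](c1cc(OCc5ccccc5)c(OCc5ccccc5)c(OCc5ccccc5)c1)[C@@H](OCc5ccccc5)C2 | intermediate
7 | 4-hydroxyacetophenone | CC(=O)c1ccc(O)cc1 | starting material
8 | 4'-(methoxymethoxy)acetophenone | CC(=O)c1ccc(OCOC)cc1 | intermediate
9 | (E)-chalcone carrying ring D at the β-carbon and MOM-protected ring B at the carbonyl | COCOc1ccc(cc1)C(=O)/C=C/c1c(OCc5ccccc5)cc(OCc5ccccc5)c2c1O[C@H](c1cc(OCc5ccccc5)c(OCc5ccccc5)c(OCc5ccccc5)c1)[C@@H](OCc5ccccc5)C2 | intermediate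
10 | 3-(benzyloxy)phenol | Oc1cccc(OCc2ccccc2)c1 | starting material
11 | 5-(benzyloxy)-2-bromophenol | Oc1cc(OCc2ccccc2)ccc1Br | intermediate
12 | 4-(benzyloxy)-1-bromo-2-(methoxymethoxy)benzene | COCOc1cc(OCc2ccccc2)ccc1Br | intermediate
13 | [4-(benzyloxy)-2-(methoxymethoxy)phenyl]lithium (not isolated) | COCOc1cc(OCc2ccccc2)ccc1[Li] | intermediate
14 | [4-(benzyloxy)-2-(methoxymethoxy)phenyl]boronic acid | COCOc1cc(OCc2ccccc2)ccc1B(O)O | intermediate
15 | (3R)-β,β-diaryl ketone, both reacting phenols as MOM ethers | COCOc1ccc(cc1)C(=O)C[C@@H](c3c(OCc5ccccc5)cc(OCc5ccccc5)c4c3O[C@H](c3cc(OCc5ccccc5)c(OCc5ccccc5)c(OCc5ccccc5)c3)[C@@H](OCc5ccccc5)C4)c3ccc(OCc5ccccc5)cc3OCOC | intermediate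
16 | (3R)-β,β-diaryl ketone with free ring A 2-OH and ring B 4'-OH | Oc1ccc(cc1)C(=O)C[C@@H](c3c(OCc5ccccc5)cc(OCc5ccccc5)c4c3O[C@H](c3cc(OCc5ccccc5)c(OCc5ccccc5)c(OCc5ccccc5)c3)[C@@H](OCc5ccccc5)C4)c3ccc(OCc5ccccc5)cc3O | intermediate
17 | (1RS,3R)-1-(4-hydroxyphenyl)-3,3-diarylpropan-1-ol, key-step precursor, both carbinol epimers | Oc1ccc(C(O)C[C@@H](c3c(OCc5ccccc5)cc(OCc5ccccc5)c4c3O[C@H](c3cc(OCc5ccccc5)c(OCc5ccccc5)c(OCc5ccccc5)c3)[C@@H](OCc5ccccc5)C4)c3ccc(OCc5ccccc5)cc3O)cc1 | intermediate
18 | (R)-para-quinone methide (not isolated) | O=C1C=CC(C=C1)=CC[C@@H](c3c(OCc5ccccc5)cc(OCc5ccccc5)c4c3O[C@H](c3cc(OCc5ccccc5)c(OCc5ccccc5)c(OCc5ccccc5)c3)[C@@H](OCc5ccccc5)C4)c3ccc(OCc5ccccc5)cc3O | intermediate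
19 | (2S,4R)-2,4-trans flavan with free 4'-OH, key-step product, seven benzyl ethers | Oc1ccc([C@@H]2C[C@@H](c3c(OCc5ccccc5)cc(OCc5ccccc5)c4c3O[C@H](c3cc(OCc5ccccc5)c(OCc5ccccc5)c(OCc5ccccc5)c3)[C@@H](OCc5ccccc5)C4)c3ccc(OCc5ccccc5)cc3O2)cc1 | intermediate
20 | CNP0220331.3 | Oc1ccc([C@@H]2C[C@@H](c3c(O)cc(O)c4c3O[C@H](c3cc(O)c(O)c(O)c3)[C@@H](O)C4)c3ccc(O)cc3O2)cc1 | target

Total step count: 14.
Longest linear sequence: 10 steps (1 → 2 → 3 → 4 → 6 → 9 → 15 → 16 → 17 → 19 → 20).

Steps most likely to fail

Step 13.
- What may go wrong: face selectivity at the methide carbon may be too low. The initial selectivity may also be eroded by acid-catalysed reopening of ring C during the time needed to ionise the carbinol. A third loss channel is intermolecular Friedel–Crafts capture of the methide by C6 of ring D.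
- Fallback: it uses known chemistry, sets out from 16 and comes back at 19. The more acidic and unhindered 4'-hydroxyl of 16 is acetylated selectively (Ac2O, Et3N, CH2Cl2, −20 °C) to the 4'-O-acetyl ketone F1. Noyori–Ikariya transfer hydrogenation with RuCl[(R,R)-TsDPEN](p-cymene) in HCO2H/Et3N should give the (1R,3R)-carbinol F2. Intramolecular Mitsunobu etherification (PPh3, DIAD, toluene, 0 °C) closes O1–C2 with inversion, the acetoxy group holding back ionisation, and gives the 4'-O-acetyl (2S,4R)-flavan F3. Methanolysis (K2CO3, MeOH/THF, 0 °C) returns 19.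

Step 10.
- What may go wrong: migratory insertion may be slow at a β-carbon flanked by two ortho oxygen substituents and deactivated by three donor oxygens, so that protodeboronation of the electron-rich boronic acid wins. Double induction with the lower unit may also be mismatched.
- Fallback: it sets out from 6 and 12, comes back at 15, and replaces catalyst control by an Evans-type auxiliary.
  - Knoevenagel–Doebner condensation of 6 with malonic acid (pyridine, piperidine, 90 °C) gives the (E)-cinnamic acid F4.
  - Its mixed pivalic anhydride (PivCl, Et3N, THF) acylates commercial (S)-4-phenyl-1,3-oxazolidin-2-one in the presence of LiCl to the N-enoyl imide F5.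
  - Bromide 12 is converted with Mg in THF into the arylmagnesium bromide F6. With CuBr·SMe2 (THF/Me2S, −40 °C) this adds to the magnesium-chelated s-cis imide from the face away from the 4-phenyl group and should give the (3R)-adduct F7.
  - AlMe3/MeONHMe·HCl exchanges the auxiliary for the Weinreb amide F8.
  - 4-(Methoxymethoxy)phenylmagnesium bromide F9, made from commercial 1-bromo-4-(methoxymethoxy)benzene and Mg, converts F8 into 15.

Step 1.
- What may go wrong: the pyrogallol polyphenoxide may oxidise in air, ring D may be C-benzylated, and base may epimerise C2 before ring E is capped.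
- Fallback: it sets out from 1 and comes back at 3. Peracetylation (Ac2O, pyridine, rt) gives the air-stable hexa-O-acetyl-(+)-gallocatechin F10. After purification this is treated with NaH and BnBr in DMF while water is metered in. Each acetate is saponified in situ and the oxygen anion is benzylated at once, so no polyphenoxide builds up, and 3 is reached without passing through 2.

Further compounds
F1 | step 13 | (3R)-4'-O-acetyl ketone with free ring A hydroxyl | CC(=O)Oc1ccc(cc1)C(=O)C[C@@H](c3c(OCc5ccccc5)cc(OCc5ccccc5)c4c3O[C@H](c3cc(OCc5ccccc5)c(OCc5ccccc5)c(OCc5ccccc5)c3)[C@@H](OCc5ccccc5)C4)c3ccc(OCc5ccccc5)cc3O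
F2 | step 13 | (1R,3R)-4'-O-acetyl carbinol | CC(=O)Oc1ccc(cc1)[C@H](O)C[C@@H](c3c(OCc5ccccc5)cc(OCc5ccccc5)c4c3O[C@H](c3cc(OCc5ccccc5)c(OCc5ccccc5)c(OCc5ccccc5)c3)[C@@H](OCc5ccccc5)C4)c3ccc(OCc5ccccc5)cc3O
F3 | step 13 | (2S,4R)-4'-O-acetyl flavan | CC(=O)Oc1ccc([C@@H]2C[C@@H](c3c(OCc5ccccc5)cc(OCc5ccccc5)c4c3O[C@H](c3cc(OCc5ccccc5)c(OCc5ccccc5)c(OCc5ccccc5)c3)[C@@H](OCc5ccccc5)C4)c3ccc(OCc5ccccc5)cc3O2)cc1
F4 | step 10 | (E)-3-(hexa-O-benzylgallocatechin-8-yl)acrylic acid | OC(=O)/C=C/c3c(OCc5ccccc5)cc(OCc5ccccc5)c4c3O[C@H](c3cc(OCc5ccccc5)c(OCc5ccccc5)c(OCc5ccccc5)c3)[C@@H](OCc5ccccc5)C4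
F5 | step 10 | (4S)-3-[(E)-3-(hexa-O-benzylgallocatechin-8-yl)acryloyl]-4-phenyl-1,3-oxazolidin-2-one | O=C1OC[C@H](c6ccccc6)N1C(=O)/C=C/c3c(OCc5ccccc5)cc(OCc5ccccc5)c4c3O[C@H](c3cc(OCc5ccccc5)c(OCc5ccccc5)c(OCc5ccccc5)c3)[C@@H](OCc5ccccc5)C4
F6 | step 10 | [4-(benzyloxy)-2-(methoxymethoxy)phenyl]magnesium bromide | COCOc1cc(OCc2ccccc2)ccc1[Mg]Br
F7 | step 10 | (4S)-4-phenyl-oxazolidinone imide of the (3R)-3,3-diarylpropanoic acid | O=C1OC[C@H](c6ccccc6)N1C(=O)C[C@@H](c3c(OCc5ccccc5)cc(OCc5ccccc5)c4c3O[C@H](c3cc(OCc5ccccc5)c(OCc5ccccc5)c(OCc5ccccc5)c3)[C@@H](OCc5ccccc5)C4)c3ccc(OCc5ccccc5)cc3OCOC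
F8 | step 10 | (3R)-3,3-diaryl-N-methoxy-N-methylpropanamide | CON(C)C(=O)C[C@@H](c3c(OCc5ccccc5)cc(OCc5ccccc5)c4c3O[C@H](c3cc(OCc5ccccc5)c(OCc5ccccc5)c(OCc5ccccc5)c3)[C@@H](OCc5ccccc5)C4)c3ccc(OCc5ccccc5)cc3OCOC
F9 | step 10 | [4-(methoxymethoxy)phenyl]magnesium bromide | COCOc1ccc([Mg]Br)cc1
F10 | step 1 | hexa-O-acetyl-(+)-gallocatechin | CC(=O)Oc1cc(OC(C)=O)c2c(c1)O[C@H](c1cc(OC(C)=O)c(OC(C)=O)c(OC(C)=O)c1)[C@@H](OC(C)=O)C2
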